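Ring A of the terminal catechin unit is read as 1,3,5-trifluorobenzene: its three mutually meta oxygens (O1 on C8a, the oxygens on C5 and C7) all enter by fluoride displacement. The key step takes an open-chain (1R,2S)-1,3-diarylpropane-1,2-diol 2-benzyl ether whose C3 aryl group is 2,4,6-trifluorophenyl; the benzylic alkoxide closes ring C by forming the O1–C8a bond, both ortho fluorines being equivalent, and benzyloxide replaces the other two fluorines in the same pot. The resulting penta-O-benzylcatechin is extended by three 4β→8 Friedel–Crafts couplings with C4-activated benzylated epicatechin, epigallocatechin gallate and epicatechin, and the 21 benzyl ethers are removed by hydrogenolysis.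

Key step: step 6

Remark: the target is read as epicatechin-(4β→8)-epigallocatechin 3-O-gallate-(4β→8)-epicatechin-(4β→8)-catechin; in step 6 the C7 fluorine is assumed to be exchanged before the C5 fluorine, which does not affect the product.

Step 1
Reactants: 1 1,3,5-trifluorobenzene; 2 methyl (S)-oxirane-2-carboxylate (methyl (S)-glycidate)
Product: 5 methyl (S)-2-hydroxy-3-(2,4,6-trifluorophenyl)propanoate, via 2,4,6-trifluorophenyllithium 3 (not isolated), via 2,4,6-trifluorophenylmagnesium bromide 4 (not isolated)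
Conditions: n-BuLi, THF, −78 °C; MgBr2·OEt2, −78 → −40 °C; CuI (10 mol %), then 2, −40 → −10 °C; H2O
Reagents that add atoms: none
Why: Ortho-lithiation (every C–H of 1 lies between two fluorines), transmetalation and copper-catalysed SN2 opening of the glycidate at its unsubstituted C3 should give the α-hydroxy ester; the stereocenter comes unchanged from 2 and no new one is set.

Step 2
Reactants: 5 methyl (S)-2-hydroxy-3-(2,4,6-trifluorophenyl)propanoate
Product: 6 methyl (S)-2-(benzyloxy)-3-(2,4,6-trifluorophenyl)propanoate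
Conditions: benzyl 2,2,2-trichloroacetimidate, TfOH (5 mol %), CH2Cl2/cyclohexane, 0 °C → rt
Reagents that add atoms: benzyl 2,2,2-trichloroacetimidate N=C(OCc1ccccc1)C(Cl)(Cl)Cl
Why: Acid-catalysed trichloroacetimidate O-benzylation avoids base, so the enolisable α-stereocenter should not epimerise; no new stereocenter.

Step 3
Reactants: 6 methyl (S)-2-(benzyloxy)-3-(2,4,6-trifluorophenyl)propanoate
Product: 7 (S)-2-(benzyloxy)-N-methoxy-N-methyl-3-(2,4,6-trifluorophenyl)propanamide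
Conditions: MeNHOMe·HCl, i-PrMgCl, THF, −20 °C
Reagents that add atoms: N,O-dimethylhydroxylamine hydrochloride CNOC.Cl
Why: Weinreb amide formation by aminolysis of the ester with the magnesium amide at −20 °C should leave the α-alkoxy stereocenter intact.

Step 4
Reactants: 7 (S)-2-(benzyloxy)-N-methoxy-N-methyl-3-(2,4,6-trifluorophenyl)propanamide; 8 4-bromo-1,2-bis(benzyloxy)benzene
Product: 10 (S)-2-(benzyloxy)-1-[3,4-bis(benzyloxy)phenyl]-3-(2,4,6-trifluorophenyl)propan-1-one, via 3,4-bis(benzyloxy)phenylmagnesium bromide 9 (not isolated)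
Conditions: 8, Mg, THF, rt; then 7, THF, 0 °C; aqueous work-up
Reagents that add atoms: none
Why: Weinreb ketone synthesis: the N-methoxy-chelated tetrahedral adduct persists until work-up, so the Grignard reagent should add once and the α-stereocenter is not touched.

Step 5
Reactants: 10 (S)-2-(benzyloxy)-1-[3,4-bis(benzyloxy)phenyl]-3-(2,4,6-trifluorophenyl)propan-1-one
Product: 11 (1R,2S)-2-(benzyloxy)-1-[3,4-bis(benzyloxy)phenyl]-3-(2,4,6-trifluorophenyl)propan-1-ol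
Conditions: Zn(BH4)2, Et2O, −20 → 0 °C
Reagents that add atoms: none
Why: Chelation-controlled reduction (Cram chelate model): zinc bridges the carbonyl and the α-benzyloxy oxygen and hydride adds from the face opposite the CH2Ar group, which should set the new carbinol center as R, anti to the benzyloxy group.

Step 6
Reactants: 11 (1R,2S)-2-(benzyloxy)-1-[3,4-bis(benzyloxy)phenyl]-3-(2,4,6-trifluorophenyl)propan-1-ol
Product: 14 (2R,3S)-3,5,7-tris(benzyloxy)-2-[3,4-bis(benzyloxy)phenyl]chromane (penta-O-benzyl-(+)-catechin), via 5,7-difluorochromane 12 (not isolated), via 7-benzyloxy-5-fluorochromane 13 (not isolated)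
Conditions: NaH (1.2 equiv), DMPU, 0 → 40 °C; then BnONa (6 equiv, from BnOH and NaH), DMPU, 110 °C
Reagents that add atoms: benzyl alcohol OCc1ccccc1
Why: Addition–elimination (SNAr): the sodium alkoxide of the benzylic hydroxyl (future O1) attacks an ortho C–F carbon (future C8a) of the trifluorophenyl ring, the Meisenheimer anion being stabilised by the two remaining meta fluorines, and fluoride leaves; benzyloxide then displaces the C7 and C5 fluorines of 12 and 13 at 110 °C, the meta-placed oxygens not deactivating these positions by resonance. The closest known reaction types are the intramolecular fluoride displacement by a tethered alkoxide that gives chromans from 3-(2-fluoroaryl)propanols and the alkoxydefluorination of polyfluorobenzenes. Ring C closes in the 6-exo-trig mode at the arene carbon; no new stereocenter is formed, and C2 (R) and C3 (S) are retained because only O–H and C–F bonds are touched, so the anti alcohol should give the 2,3-trans flavan. The selectivities needed are ring closure before intermolecular attack (only NaH is present in the first stage), six- over five-membered closure (the C3 oxygen is benzylated) and the choice of ortho fluorine (the two are equivalent by symmetry).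

Step 7
Reactants: 15 (−)-epicatechin
Product: 16 5,7,3',4'-tetra-O-benzyl-(−)-epicatechin
Conditions: BnBr (4.5 equiv), K2CO3, DMF, 0 °C → rt, Ar
Reagents that add atoms: benzyl bromide BrCc1ccccc1
Why: Williamson etherification of the four phenols under carbonate base should leave the aliphatic 3-hydroxyl free; no stereocenter is touched.

Step 8
Reactants: 16 5,7,3',4'-tetra-O-benzyl-(−)-epicatechin
Product: 17 (2R,3R,4S)-5,7,3',4'-tetra-O-benzyl-4-(2-ethoxyethoxy)flavan-3-ol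
Conditions: DDQ, 2-ethoxyethanol, CH2Cl2, rt
Reagents that add atoms: 2-ethoxyethanol CCOCCO
Why: Benzylic oxidation by hydride abstraction with DDQ gives the C4 cation stabilised by the 5,7-dialkoxy ring A, which the alcohol should trap from the β face, trans to the 3-hydroxyl and 2-aryl groups, setting C4 as S (4β).

Step 9
Reactants: 17 (2R,3R,4S)-5,7,3',4'-tetra-O-benzyl-4-(2-ethoxyethoxy)flavan-3-ol; 14 penta-O-benzyl-(+)-catechin
Product: 18 5,7,3',4'-tetra-O-benzylepicatechin-(4β→8)-3,5,7,3',4'-penta-O-benzylcatechin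
Conditions: 14 (2.5 equiv, excess recovered), TMSOTf (cat.), CH2Cl2, −78 °C; Et3N
Reagents that add atoms: none
Why: Lewis acid-mediated Friedel–Crafts alkylation of C8 of 14 by the flavan-4-yl cation from 17: attack anti to the cis 2-aryl and 3-hydroxyl groups should set the new C4 center as 4β (3,4-trans), and the excess of 14 suppresses self-condensation of 17.

Step 10
Reactants: 19 (−)-epigallocatechin
Product: 20 5,7,3',4',5'-penta-O-benzyl-(−)-epigallocatechin
Conditions: BnBr (5.5 equiv), K2CO3, DMF, 0 °C → rt, Ar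
Reagents that add atoms: benzyl bromide BrCc1ccccc1
Why: Williamson etherification of the five phenols under carbonate base with exclusion of air (the pyrogallol ring is oxidation-prone) should leave the aliphatic 3-hydroxyl free; the C2 and C3 centers are not touched.

Step 11
Reactants: 20 5,7,3',4',5'-penta-O-benzyl-(−)-epigallocatechin
Product: 21 (2R,3R,4S)-5,7,3',4',5'-penta-O-benzyl-4-(2-ethoxyethoxy)epigallocatechin
Conditions: DDQ, 2-ethoxyethanol, CH2Cl2, rt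
Reagents that add atoms: 2-ethoxyethanol CCOCCO
Why: DDQ benzylic oxidation as in step 8, carried out while the 3-hydroxyl is still free so that no electron-withdrawing ester retards hydride abstraction: the C4 cation should be trapped by the alcohol from the β face, trans to the 3-hydroxyl and 2-aryl groups, setting C4 as S (4β).

Step 12
Reactants: 21 (2R,3R,4S)-5,7,3',4',5'-penta-O-benzyl-4-(2-ethoxyethoxy)epigallocatechin; 22 3,4,5-tris(benzyloxy)benzoic acid (tri-O-benzylgallic acid)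
Product: 23 (2R,3R,4S)-4-(2-ethoxyethoxy)-octa-O-benzylepigallocatechin 3-O-gallate
Conditions: DCC, DMAP (cat.), CH2Cl2, 0 °C → rt
Reagents that add atoms: none
Why: Steglich esterification: the O-acylisourea formed from 22 and DCC is passed on by DMAP to the secondary 3-hydroxyl under neutral conditions that the acid-labile C4 ether tolerates; no C–O bond at a stereocenter is broken, so C2, C3 and C4 are retained.

Step 13
Reactants: 23 (2R,3R,4S)-4-(2-ethoxyethoxy)-octa-O-benzylepigallocatechin 3-O-gallate; 18 tetra-O-benzylepicatechin-(4β→8)-penta-O-benzylcatechin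
Product: 24 octa-O-benzyl-EGCG-(4β→8)-tetra-O-benzylepicatechin-(4β→8)-penta-O-benzylcatechin
Conditions: 18 (2 equiv, excess recovered), TMSOTf (cat.), CH2Cl2, −78 → −40 °C; Et3N
Reagents that add atoms: none
Why: Friedel–Crafts alkylation at the free C8 of the upper unit of 18: the 3-O-galloyl carbonyl can shield the α face of the C4 cation (anchimeric assistance through a dioxolenium ion), so the nucleophile should enter from the β face and set C4 as 4β.

Step 14
Reactants: 17 (2R,3R,4S)-5,7,3',4'-tetra-O-benzyl-4-(2-ethoxyethoxy)flavan-3-ol; 24 octa-O-benzyl-EGCG-(4β→8)-tetra-O-benzylepicatechin-(4β→8)-penta-O-benzylcatechin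
Product: 25 tetra-O-benzylepicatechin-(4β→8)-octa-O-benzyl-EGCG-(4β→8)-tetra-O-benzylepicatechin-(4β→8)-penta-O-benzylcatechin
Conditions: 24 (2 equiv, excess recovered), TMSOTf (cat.), CH2Cl2, −78 °C; Et3N
Reagents that add atoms: none
Why: Friedel–Crafts alkylation at C8 of the gallate unit, the only unit of 24 with a free C8, by the cation from 17, which should again be attacked anti to its 2-aryl and 3-hydroxyl groups to set the last C4 center as 4β.

Step 15
Reactants: 25 protected tetramer (21 benzyl ethers)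
Product: 26 epicatechin-(4β→8)-epigallocatechin 3-O-gallate-(4β→8)-epicatechin-(4β→8)-catechin (CNP0332815.1)
Conditions: H2 (1 atm), Pd(OH)2/C, THF/MeOH/H2O, rt
Reagents that add atoms: none
Why: Hydrogenolysis of the 21 benzyl ethers should release all phenols and the C3 hydroxyl of the catechin unit, while the gallate ester, the interflavan bonds and all eleven stereocenters are unaffected.

Compound list

1 | 1,3,5-trifluorobenzene | Fc1cc(F)cc(F)c1 | starting material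
2 | methyl (S)-oxirane-2-carboxylate | COC(=O)[C@@H]1CO1 | starting material
3 | 2,4,6-trifluorophenyllithium | [Li]c1c(F)cc(F)cc1F | intermediate
4 | 2,4,6-trifluorophenylmagnesium bromide | Br[Mg]c1c(F)cc(F)cc1F | intermediate
5 | methyl (S)-2-hydroxy-3-(2,4,6-trifluorophenyl)propanoate | COC(=O)[C@@H](O)Cc1c(F)cc(F)cc1F | intermediate
6 | methyl (S)-2-(benzyloxy)-3-(2,4,6-trifluorophenyl)propanoate | COC(=O)[C@@H](OCc1ccccc1)Cc1c(F)cc(F)cc1F | intermediate
7 | (S)-2-(benzyloxy)-N-methoxy-N-methyl-3-(2,4,6-trifluorophenyl)propanamide | CON(C)C(=O)[C@@H](OCc1ccccc1)Cc1c(F)cc(F)cc1F | intermediate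
8 | 4-bromo-1,2-bis(benzyloxy)benzene | Brc1ccc(OCc2ccccc2)c(OCc2ccccc2)c1 | starting material
9 | 3,4-bis(benzyloxy)phenylmagnesium bromide | Br[Mg]c1ccc(OCc2ccccc2)c(OCc2ccccc2)c1 | intermediate
10 | (S)-2-(benzyloxy)-1-[3,4-bis(benzyloxy)phenyl]-3-(2,4,6-trifluorophenyl)propan-1-one | O=C(c1ccc(OCc2ccccc2)c(OCc2ccccc2)c1)[C@@H](OCc1ccccc1)Cc1c(F)cc(F)cc1F | intermediate
11 | (1R,2S)-2-(benzyloxy)-1-[3,4-bis(benzyloxy)phenyl]-3-(2,4,6-trifluorophenyl)propan-1-ol | O[C@H](c1ccc(OCc2ccccc2)c(OCc2ccccc2)c1)[C@@H](OCc1ccccc1)Cc1c(F)cc(F)cc1F | intermediate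
12 | (2R,3S)-3-(benzyloxy)-2-[3,4-bis(benzyloxy)phenyl]-5,7-difluorochromane | Fc1cc(F)c2c(c1)O[C@H](c1ccc(OCc3ccccc3)c(OCc3ccccc3)c1)[C@@H](OCc1ccccc1)C2 | intermediate
13 | (2R,3S)-3,7-bis(benzyloxy)-2-[3,4-bis(benzyloxy)phenyl]-5-fluorochromane | C(Oc1cc(F)c2c(c1)O[C@H](c1ccc(OCc3ccccc3)c(OCc3ccccc3)c1)[C@@H](OCc1ccccc1)C2)c1ccccc1 | intermediate
14 | (2R,3S)-3,5,7-tris(benzyloxy)-2-[3,4-bis(benzyloxy)phenyl]chromane (penta-O-benzyl-(+)-catechin) | c1c(OCc5ccccc5)cc(OCc5ccccc5)c2c1O[C@H](c1ccc(OCc5ccccc5)c(OCc5ccccc5)c1)[C@@H](OCc5ccccc5)C2 | intermediate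
15 | (−)-epicatechin | C1c2c(O)cc(O)cc2O[C@H](c2ccc(O)c(O)c2)[C@@H]1O | starting material
16 | 5,7,3',4'-tetra-O-benzyl-(−)-epicatechin | C1c2c(OCc5ccccc5)cc(OCc5ccccc5)cc2O[C@H](c2ccc(OCc5ccccc5)c(OCc5ccccc5)c2)[C@@H]1O | intermediate
17 | (2R,3R,4S)-5,7,3',4'-tetra-O-benzyl-4-(2-ethoxyethoxy)flavan-3-ol | CCOCCO[C@H]1c2c(OCc5ccccc5)cc(OCc5ccccc5)cc2O[C@H](c2ccc(OCc5ccccc5)c(OCc5ccccc5)c2)[C@@H]1O | intermediate
18 | 5,7,3',4'-tetra-O-benzylepicatechin-(4β→8)-3,5,7,3',4'-penta-O-benzylcatechin | c1c(OCc5ccccc5)cc(OCc5ccccc5)c2c1O[C@H](c1ccc(OCc5ccccc5)c(OCc5ccccc5)c1)[C@H](O)[C@H]2c1c(OCc5ccccc5)cc(OCc5ccccc5)c2c1O[C@H](c1ccc(OCc5ccccc5)c(OCc5ccccc5)c1)[C@@H](OCc5ccccc5)C2 | intermediate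
19 | (−)-epigallocatechin | O[C@@H]1Cc2c(O)cc(O)cc2O[C@@H]1c1cc(O)c(O)c(O)c1 | starting material
20 | 5,7,3',4',5'-penta-O-benzyl-(−)-epigallocatechin | O[C@@H]1Cc2c(OCc5ccccc5)cc(OCc5ccccc5)cc2O[C@@H]1c1cc(OCc5ccccc5)c(OCc5ccccc5)c(OCc5ccccc5)c1 | intermediate
21 | (2R,3R,4S)-5,7,3',4',5'-penta-O-benzyl-4-(2-ethoxyethoxy)epigallocatechin | O[C@@H]1[C@@H](OCCOCC)c2c(OCc5ccccc5)cc(OCc5ccccc5)cc2O[C@@H]1c1cc(OCc5ccccc5)c(OCc5ccccc5)c(OCc5ccccc5)c1 | intermediate
22 | 3,4,5-tris(benzyloxy)benzoic acid | OC(=O)c1cc(OCc2ccccc2)c(OCc2ccccc2)c(OCc2ccccc2)c1 | starting material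
23 | (2R,3R,4S)-4-(2-ethoxyethoxy)-octa-O-benzylepigallocatechin 3-O-gallate | O=C(O[C@@H]1[C@@H](OCCOCC)c2c(OCc5ccccc5)cc(OCc5ccccc5)cc2O[C@@H]1c1cc(OCc5ccccc5)c(OCc5ccccc5)c(OCc5ccccc5)c1)c1cc(OCc5ccccc5)c(OCc5ccccc5)c(OCc5ccccc5)c1 | intermediate
24 | octa-O-benzyl-EGCG-(4β→8)-tetra-O-benzylepicatechin-(4β→8)-penta-O-benzylcatechin | O=C(O[C@@H]1[C@@H](c2c(OCc5ccccc5)cc(OCc5ccccc5)c3c2O[C@H](c2ccc(OCc5ccccc5)c(OCc5ccccc5)c2)[C@H](O)[C@H]3c2c(OCc5ccccc5)cc(OCc5ccccc5)c3c2O[C@H](c2ccc(OCc5ccccc5)c(OCc5ccccc5)c2)[C@@H](OCc5ccccc5)C3)c2c(OCc5ccccc5)cc(OCc5ccccc5)cc2O[C@@H]1c1cc(OCc5ccccc5)c(OCc5ccccc5)c(OCc5ccccc5)c1)c1cc(OCc5ccccc5)c(OCc5ccccc5)c(OCc5ccccc5)c1 | intermediate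
25 | tetra-O-benzylepicatechin-(4β→8)-octa-O-benzyl-EGCG-(4β→8)-tetra-O-benzylepicatechin-(4β→8)-penta-O-benzylcatechin | O=C(O[C@@H]1[C@@H](c2c(OCc5ccccc5)cc(OCc5ccccc5)c3c2O[C@H](c2ccc(OCc5ccccc5)c(OCc5ccccc5)c2)[C@H](O)[C@H]3c2c(OCc5ccccc5)cc(OCc5ccccc5)c3c2O[C@H](c2ccc(OCc5ccccc5)c(OCc5ccccc5)c2)[C@@H](OCc5ccccc5)C3)c2c(OCc5ccccc5)cc(OCc5ccccc5)c([C@H]3c4c(OCc5ccccc5)cc(OCc5ccccc5)cc4O[C@H](c4ccc(OCc5ccccc5)c(OCc5ccccc5)c4)[C@@H]3O)c2O[C@@H]1c1cc(OCc5ccccc5)c(OCc5ccccc5)c(OCc5ccccc5)c1)c1cc(OCc5ccccc5)c(OCc5ccccc5)c(OCc5ccccc5)c1 | intermediate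
26 | epicatechin-(4β→8)-epigallocatechin 3-O-gallate-(4β→8)-epicatechin-(4β→8)-catechin (CNP0332815.1) | O=C(O[C@@H]1[C@@H](c2c(O)cc(O)c3c2O[C@H](c2ccc(O)c(O)c2)[C@H](O)[C@H]3c2c(O)cc(O)c3c2O[C@H](c2ccc(O)c(O)c2)[C@@H](O)C3)c2c(O)cc(O)c([C@H]3c4c(O)cc(O)cc4O[C@H](c4ccc(O)c(O)c4)[C@@H]3O)c2O[C@@H]1c1cc(O)c(O)c(O)c1)c1cc(O)c(O)c(O)c1 | target

Total step count: 15 steps.
Longest linear sequence: 10 steps (steps 1, 2, 3, 4, 5, 6, 9, 13, 14, 15).

Steps most likely to fail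

Step 6. The intermolecular displacement of the last, least activated fluorine may stall under conditions the benzyl ethers tolerate, or benzyloxide may attack both ortho positions before ring closure is complete. The fallback sets out from 1 and comes back at 14; it reverses the order of the three displacements. Two fluorines of 1 are exchanged while the ring is still activated (BnOH, NaH, NMP, 80 °C) to give 1,3-bis(benzyloxy)-5-fluorobenzene F1. Lithiation between fluorine and benzyloxy (n-BuLi, THF, −78 °C), transmetalation and copper-catalysed opening of 2 give methyl (S)-3-[2,4-bis(benzyloxy)-6-fluorophenyl]-2-hydroxypropanoate F2. The operations of steps 2 to 5 then give methyl (S)-2-(benzyloxy)-3-[2,4-bis(benzyloxy)-6-fluorophenyl]propanoate F3, (S)-2-(benzyloxy)-3-[2,4-bis(benzyloxy)-6-fluorophenyl]-N-methoxy-N-methylpropanamide F4, (S)-2-(benzyloxy)-3-[2,4-bis(benzyloxy)-6-fluorophenyl]-1-[3,4-bis(benzyloxy)phenyl]propan-1-one F5 and (1R,2S)-2-(benzyloxy)-3-[2,4-bis(benzyloxy)-6-fluorophenyl]-1-[3,4-bis(benzyloxy)phenyl]propan-1-ol F6. Only the intramolecular fluoride displacement then remains (NaH, DMF, 80 °C), and it closes ring C through the same O1–C8a bond to give 14.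

Step 13. Ionisation at C4 may be slow next to the electron-withdrawing 3-O-galloyl group, so that the hindered dimer is alkylated slowly and self-condensation of the electrophile or loss of facial control takes over. The fallback sets out from 18 and comes back at 26; it couples the electrophile with its 3-hydroxyl still free and puts the gallate on afterwards. The 3-hydroxyl of 18 is capped as a benzyl ether (NaH, BnBr, DMF, 0 °C) to give 3,5,7,3',4'-penta-O-benzylepicatechin-(4β→8)-3,5,7,3',4'-penta-O-benzylcatechin F7. Coupling of 21 with F7 (TMSOTf, CH2Cl2, −78 °C) gives penta-O-benzylepigallocatechin-(4β→8)-penta-O-benzylepicatechin-(4β→8)-penta-O-benzylcatechin F8, whose only free hydroxyl is at C3 of the epigallocatechin unit. Steglich esterification with 22 (DCC, DMAP, CH2Cl2) gives octa-O-benzyl-EGCG-(4β→8)-penta-O-benzylepicatechin-(4β→8)-penta-O-benzylcatechin F9. Coupling with 17 (TMSOTf, CH2Cl2, −78 °C) gives the 3-O-benzyl protected tetramer F10, and hydrogenolysis (H2, Pd(OH)2/C, THF/MeOH/H2O) removes every benzyl ether to give 26.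

Step 14. The electrophile may self-condense through its own free C8, attack at a C6 position of the trimer may compete, and prolonged exposure of the hindered trimer to the Lewis acid may scramble the existing interflavan bonds. The fallback sets out from 16 and comes back at 26; it blocks C8 of the electrophile. Bromination (NBS, CH2Cl2, −78 °C → rt) gives 8-bromo-5,7,3',4'-tetra-O-benzyl-(−)-epicatechin F11. DDQ and 2-ethoxyethanol give (2R,3R,4S)-8-bromo-5,7,3',4'-tetra-O-benzyl-4-(2-ethoxyethoxy)flavan-3-ol F12, which cannot self-condense and is coupled 1:1 with 24 (TMSOTf, CH2Cl2, −78 °C) to the 8-bromo protected tetramer F13. Hydrogenolysis (H2, Pd(OH)2/C, Et3N, THF/MeOH/H2O) removes the bromine together with the benzyl ethers and gives 26.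

Further compounds

F1 | step 6 | 1,3-bis(benzyloxy)-5-fluorobenzene | Fc1cc(OCc2ccccc2)cc(OCc2ccccc2)c1
F2 | step 6 | methyl (S)-3-[2,4-bis(benzyloxy)-6-fluorophenyl]-2-hydroxypropanoate | COC(=O)[C@@H](O)Cc1c(F)cc(OCc2ccccc2)cc1OCc1ccccc1
F3 | step 6 | methyl (S)-2-(benzyloxy)-3-[2,4-bis(benzyloxy)-6-fluorophenyl]propanoate | COC(=O)[C@@H](OCc1ccccc1)Cc1c(F)cc(OCc2ccccc2)cc1OCc1ccccc1
F4 | step 6 | (S)-2-(benzyloxy)-3-[2,4-bis(benzyloxy)-6-fluorophenyl]-N-methoxy-N-methylpropanamide | CON(C)C(=O)[C@@H](OCc1ccccc1)Cc1c(F)cc(OCc2ccccc2)cc1OCc1ccccc1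
F5 | step 6 | (S)-2-(benzyloxy)-3-[2,4-bis(benzyloxy)-6-fluorophenyl]-1-[3,4-bis(benzyloxy)phenyl]propan-1-one | O=C(c1ccc(OCc2ccccc2)c(OCc2ccccc2)c1)[C@@H](OCc1ccccc1)Cc1c(F)cc(OCc2ccccc2)cc1OCc1ccccc1
F6 | step 6 | (1R,2S)-2-(benzyloxy)-3-[2,4-bis(benzyloxy)-6-fluorophenyl]-1-[3,4-bis(benzyloxy)phenyl]propan-1-ol | O[C@H](c1ccc(OCc2ccccc2)c(OCc2ccccc2)c1)[C@@H](OCc1ccccc1)Cc1c(F)cc(OCc2ccccc2)cc1OCc1ccccc1
F7 | step 13 | 3,5,7,3',4'-penta-O-benzylepicatechin-(4β→8)-3,5,7,3',4'-penta-O-benzylcatechin | c1c(OCc5ccccc5)cc(OCc5ccccc5)c2c1O[C@H](c1ccc(OCc5ccccc5)c(OCc5ccccc5)c1)[C@H](OCc5ccccc5)[C@H]2c1c(OCc5ccccc5)cc(OCc5ccccc5)c2c1O[C@H](c1ccc(OCc5ccccc5)c(OCc5ccccc5)c1)[C@@H](OCc5ccccc5)C2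
F8 | step 13 | penta-O-benzylepigallocatechin-(4β→8)-penta-O-benzylepicatechin-(4β→8)-penta-O-benzylcatechin | O[C@@H]1[C@@H](c2c(OCc5ccccc5)cc(OCc5ccccc5)c3c2O[C@H](c2ccc(OCc5ccccc5)c(OCc5ccccc5)c2)[C@H](OCc5ccccc5)[C@H]3c2c(OCc5ccccc5)cc(OCc5ccccc5)c3c2O[C@H](c2ccc(OCc5ccccc5)c(OCc5ccccc5)c2)[C@@H](OCc5ccccc5)C3)c2c(OCc5ccccc5)cc(OCc5ccccc5)cc2O[C@@H]1c1cc(OCc5ccccc5)c(OCc5ccccc5)c(OCc5ccccc5)c1
F9 | step 13 | octa-O-benzyl-EGCG-(4β→8)-penta-O-benzylepicatechin-(4β→8)-penta-O-benzylcatechin | O=C(O[C@@H]1[C@@H](c2c(OCc5ccccc5)cc(OCc5ccccc5)c3c2O[C@H](c2ccc(OCc5ccccc5)c(OCc5ccccc5)c2)[C@H](OCc5ccccc5)[C@H]3c2c(OCc5ccccc5)cc(OCc5ccccc5)c3c2O[C@H](c2ccc(OCc5ccccc5)c(OCc5ccccc5)c2)[C@@H](OCc5ccccc5)C3)c2c(OCc5ccccc5)cc(OCc5ccccc5)cc2O[C@@H]1c1cc(OCc5ccccc5)c(OCc5ccccc5)c(OCc5ccccc5)c1)c1cc(OCc5ccccc5)c(OCc5ccccc5)c(OCc5ccccc5)c1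
F10 | step 13 | 3-O-benzyl protected tetramer (25 with a benzyl ether at C3 of the lower epicatechin unit) | O=C(O[C@@H]1[C@@H](c2c(OCc5ccccc5)cc(OCc5ccccc5)c3c2O[C@H](c2ccc(OCc5ccccc5)c(OCc5ccccc5)c2)[C@H](OCc5ccccc5)[C@H]3c2c(OCc5ccccc5)cc(OCc5ccccc5)c3c2O[C@H](c2ccc(OCc5ccccc5)c(OCc5ccccc5)c2)[C@@H](OCc5ccccc5)C3)c2c(OCc5ccccc5)cc(OCc5ccccc5)c([C@H]3c4c(OCc5ccccc5)cc(OCc5ccccc5)cc4O[C@H](c4ccc(OCc5ccccc5)c(OCc5ccccc5)c4)[C@@H]3O)c2O[C@@H]1c1cc(OCc5ccccc5)c(OCc5ccccc5)c(OCc5ccccc5)c1)c1cc(OCc5ccccc5)c(OCc5ccccc5)c(OCc5ccccc5)c1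
F11 | step 14 | 8-bromo-5,7,3',4'-tetra-O-benzyl-(−)-epicatechin | C1c2c(OCc5ccccc5)cc(OCc5ccccc5)c(Br)c2O[C@H](c2ccc(OCc5ccccc5)c(OCc5ccccc5)c2)[C@@H]1O
F12 | step 14 | (2R,3R,4S)-8-bromo-5,7,3',4'-tetra-O-benzyl-4-(2-ethoxyethoxy)flavan-3-ol | CCOCCO[C@H]1c2c(OCc5ccccc5)cc(OCc5ccccc5)c(Br)c2O[C@H](c2ccc(OCc5ccccc5)c(OCc5ccccc5)c2)[C@@H]1O
F13 | step 14 | 8-bromo protected tetramer (25 with bromine at C8 of the top epicatechin unit) | O=C(O[C@@H]1[C@@H](c2c(OCc5ccccc5)cc(OCc5ccccc5)c3c2O[C@H](c2ccc(OCc5ccccc5)c(OCc5ccccc5)c2)[C@H](O)[C@H]3c2c(OCc5ccccc5)cc(OCc5ccccc5)c3c2O[C@H](c2ccc(OCc5ccccc5)c(OCc5ccccc5)c2)[C@@H](OCc5ccccc5)C3)c2c(OCc5ccccc5)cc(OCc5ccccc5)c([C@H]3c4c(OCc5ccccc5)cc(OCc5ccccc5)c(Br)c4O[C@H](c4ccc(OCc5ccccc5)c(OCc5ccccc5)c4)[C@@H]3O)c2O[C@@H]1c1cc(OCc5ccccc5)c(OCc5ccccc5)c(OCc5ccccc5)c1)c1cc(OCc5ccccc5)c(OCc5ccccc5)c(OCc5ccccc5)c1
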